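## Retrosynthetic overview

1. Numbering used throughout (2-oxaspiro[4.5]decane): O2, C1 = OCH2, C3 = CH carrying the tetraenyl chain, C4 = ring CH2, C5 = spiro carbon, C6 = C(OH)Me, C9 = ylidene carbon, C10 = CH(CH2)3OH. The (Z)-enal and the hydroxypropyl chain come together from a temporary eight-membered (Z)-enoate lactone (intramolecular HWE on a C9 ketone, later opened by i-Bu2AlH and oxidised with MnO2). The tetraenyl chain is built from a C3 CH2O handle by Wittig, Takai and Negishi steps, and the C6 carbinol by methyl addition to a C6 ketone.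
2. Key disconnection: the oxolane is cut at C4–C5 and O2–C1, a LiI-catalysed formal (3+2) cycloaddition of (R)-benzyl glycidyl ether (O2–C3–C4) with an α-methylene cyclohexanone (C1=C5). The C4–C5 bond is the ring-closing event.
3. Enabling feature: O2–C1–C5–C6(O) is a β-alkoxy-ketone array, so C5 is the α-carbon of the C6 carbonyl and becomes an enolate as soon as an alkoxide adds to C1. The O2–C3(H)–C4H2 edge of the oxolane is a glycidol epoxide whose CH2 the catalyst turns into an alkyl iodide.
4. C10 is set by Cu-catalysed asymmetric conjugate addition of a mixed alkyl[(trimethylsilyl)methyl]zinc reagent to 1,4-dioxaspiro[4.5]dec-6-en-8-one. Mannich trapping of the zinc enolate leads to the α-methylene ketone.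
5. Ring order: cyclohexane (bought) → oxolane (key step, C5 set from C10) → temporary eight-membered lactone (formed, later opened).

Key step: step 4

Remark: the spirocyclic intermediates are named on the 2-oxaspiro[4.5]decane numbering of the target (ketal written as a 9,9-ethylenedioxy substituent); the phosphoramidite antipode is assumed to be the one that gives the 6S adduct; the (trimethylsilyl)methyl group on zinc is assumed not to transfer; the phosphonate α-carbon of the ester made in step 7 is an inconsequential epimer mixture.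

## Route

Step 1
Reactants: 1 tert-butyl(3-iodopropoxy)dimethylsilane
Product: 3 {3-[(tert-butyldimethylsilyl)oxy]propyl}[(trimethylsilyl)methyl]zinc, via alkylzinc iodide 2 (not isolated)
Conditions: Zn dust (activated with BrCH2CH2Br and Me3SiCl), THF, 35 °C; then Me3SiCH2Li (pentane), −30 → 0 °C; THF exchanged for toluene, LiI filtered off
Reagents that add atoms: zinc, [Zn]; (trimethylsilyl)methyllithium, [Li]C[Si](C)(C)C
Why: Direct insertion of activated zinc into the primary iodide gives the alkylzinc iodide, and transmetalation with Me3SiCH2Li converts it into a mixed diorganozinc whose (trimethylsilyl)methyl group serves as a non-transferable ligand, so one equivalent of the functionalised chain suffices and the silyl ether is inert throughout.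

Step 2
Reactants: 4 1,4-dioxaspiro[4.5]dec-6-en-8-one; 3 mixed diorganozinc
Product: 6 (6S,7R)-6-{3-[(tert-butyldimethylsilyl)oxy]propyl}-7-[(dimethylamino)methyl]-1,4-dioxaspiro[4.5]decan-8-one, via zinc enolate 5 (not isolated)
Conditions: Cu(OTf)2 (2 mol%), (R)-BINOL-derived N,N-bis[(S)-1-phenylethyl]phosphoramidite (4 mol%), toluene, −20 °C; then N,N-dimethylmethyleneiminium iodide, THF, −20 → 0 °C
Reagents that add atoms: N,N-dimethylmethyleneiminium iodide, C=[N+](C)C.[I-]
Why: Copper/phosphoramidite-catalysed asymmetric conjugate addition of a diorganozinc to a 4,4-disubstituted cyclohex-2-enone should set C6 (the later C10) under catalyst control with transfer of the functionalised alkyl group only, and the regiospecific zinc enolate is intercepted by the iminium salt in a Mannich reaction trans to the new chain (this second centre is erased in step 3).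

Step 3
Reactants: 6 Mannich base
Product: 8 (S)-6-{3-[(tert-butyldimethylsilyl)oxy]propyl}-7-methylidene-1,4-dioxaspiro[4.5]decan-8-one, via ammonium iodide 7 (not isolated)
Conditions: MeI, Et2O, rt; then aq. NaHCO3, CH2Cl2, rt
Reagents that add atoms: none
Why: Quaternisation of the Mannich base and E1cB loss of trimethylamine is the classical α-methylenation of a ketone and leaves the ketal and the silyl ether untouched.

Step 4
Reactants: 8 α-methylene ketone; 9 (R)-2-[(benzyloxy)methyl]oxirane
Product: 12 (3R,5S,10S)-3-[(benzyloxy)methyl]-10-{3-[(tert-butyldimethylsilyl)oxy]propyl}-9,9-(ethylenedioxy)-2-oxaspiro[4.5]decan-6-one, via lithium iodoalkoxide 10 (not isolated), via lithium enolate 11 (not isolated)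
Conditions: LiI (30 mol%), THF, 45 °C, 8 added slowly to 9 (1.5 equiv) and LiI
Reagents that add atoms: none
Why: Proposed new method: iodide should open epoxide 9 at its CH2 terminus (SN2) to the lithium β-iodoalkoxide 10, whose oxygen adds to the exocyclic methylene of 8 (oxa-Michael) and thereby generates the tetrasubstituted enolate 11 regiospecifically at the future spiro carbon; this enolate then displaces iodide intramolecularly, forming the C4–C5 bond and returning LiI, so the whole is a halide-catalysed formal (3+2) cycloaddition of an epoxide (C–C–O unit) with an enone C=C. The closest known reaction types are the LiBr- or iodide-catalysed (3+2) cycloadditions of epoxides with isocyanates and with CO2 (same halohydrin-alkoxide relay, a heterocumulene in place of the enone) and Michael-initiated ring closures of enolates onto alkyl halides. The oxolane closes in the 5-exo-tet mode with the enolate double bond exocyclic to the new ring, which is stereoelectronically allowed, whereas O-alkylation would need a seven-membered ring. The new quaternary centre C5 is controlled by the neighbouring C10 stereocentre: A(1,2) strain with the C1 methylene puts the silyloxypropyl chain pseudoaxial on the enolate, so C4 should bond to the opposite face (C4 anti to the chain, the OCH2 arm syn), while C3 is carried over unchanged from the epoxide because its C–O bond is never broken. The step needs attack of iodide at the primary epoxide carbon (secured by the unhindered glycidyl CH2), alkoxide addition to the exo-methylene instead of enolisation (secured by the unhindered, highly electrophilic terminus) and ring closure faster than Michael oligomerisation of 8 (secured by the primary iodide five atoms from the enolate carbon and by slow addition of 8).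

Step 5
Reactants: 12 spiro ketone
Product: 13 (3R,5S,6S,10S)-3-[(benzyloxy)methyl]-10-{3-[(tert-butyldimethylsilyl)oxy]propyl}-9,9-(ethylenedioxy)-6-methyl-2-oxaspiro[4.5]decan-6-ol
Conditions: MeLi, CeCl3 (anhydrous), THF, −78 °C
Reagents that add atoms: methyllithium, [Li]C
Why: The organocerium reagent adds 1,2 to the hindered, enolisable ketone without deprotonating it, and it should enter from the face of C4 because the pseudoaxial C10 chain blocks the axial trajectory on the other face, placing methyl syn to C4 and hydroxyl syn to C1 (6S).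

Step 6
Reactants: 13 tertiary alcohol
Product: 14 (3R,5S,6S,10S)-3-[(benzyloxy)methyl]-6-hydroxy-10-(3-hydroxypropyl)-6-methyl-2-oxaspiro[4.5]decan-9-one
Conditions: 1 M HCl, THF, rt
Reagents that add atoms: water, O
Why: Aqueous acid hydrolyses the dioxolane to the C9 ketone and cleaves the primary silyl ether in the same operation (acetal hydrolysis and desilylation), while the benzyl ether and the tertiary alcohol survive.

Step 7
Reactants: 14 keto diol; 15 2-(diethoxyphosphoryl)propanoic acid
Product: 16 3-[(3R,5S,6S,10S)-3-[(benzyloxy)methyl]-6-hydroxy-6-methyl-9-oxo-2-oxaspiro[4.5]decan-10-yl]propyl 2-(diethoxyphosphoryl)propanoate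
Conditions: EDC·HCl, DMAP (cat.), CH2Cl2, 0 °C → rt
Reagents that add atoms: none
Why: Carbodiimide esterification acylates the primary alcohol selectively, the hindered tertiary alcohol being unreactive.

Step 8
Reactants: 16 phosphono ester
Product: 17 lactone: (3R,5S,6S,10R)-3-[(benzyloxy)methyl]-6-hydroxy-6-methyl-2-oxaspiro[4.5]decane whose C9 carries a (Z)-1-carboxyethylidene group lactonised with the oxygen of the C10 3-oxypropyl chain (eight-membered ring)
Conditions: LiCl, DBU, MeCN (0.002 M, slow addition), rt → 50 °C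
Reagents that add atoms: none
Why: Intramolecular Horner–Wadsworth–Emmons olefination of the C9 ketone by the tethered, lithium-chelated phosphonate closes the eight-membered lactone, whose ring can only hold the cis-enoate, so the acyl carbon is fixed syn to C10 (Z).

Step 9
Reactants: 17 benzyl ether lactone
Product: 18 lactone as 17 with a 3-(hydroxymethyl) group
Conditions: H2 (1 atm), Pd(OH)2/C, EtOAc, rt
Reagents that add atoms: none
Why: Hydrogenolysis of the benzyl ether is fast, whereas the tetrasubstituted conjugated lactone alkene should be too hindered to be hydrogenated under these conditions.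

Step 10
Reactants: 18 primary alcohol
Product: 19 lactone as 17 with a 3-formyl group
Conditions: DMP, CH2Cl2, 0 °C → rt
Reagents that add atoms: none
Why: Dess–Martin oxidation gives the aldehyde under neutral conditions that neither touch the tertiary alcohol nor epimerise the α-alkoxy centre C3.

Step 11
Reactants: 19 aldehyde; 20 2-(triphenylphosphoranylidene)propanal
Product: 21 lactone as 17 with a 3-[(1E)-2-methyl-3-oxoprop-1-en-1-yl] group
Conditions: toluene, 80 °C
Reagents that add atoms: none
Why: The stabilised ylide reacts only with the aldehyde (Wittig reaction) and should give the (E)-2-methyl enal.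

Step 12
Reactants: 21 enal
Product: 22 lactone as 17 with a 3-[(1E,3E)-4-iodo-2-methylbuta-1,3-dien-1-yl] group
Conditions: CrCl2, CHI3, THF/dioxane, 0 °C → rt
Reagents that add atoms: iodoform, IC(I)I
Why: Takai olefination homologates the enal to the (E)-iodoalkene through a geminal dichromium reagent that does not react with the lactone or the free tertiary alcohol.

Step 13
Reactants: 23 5-bromo-2-methylpent-2-ene
Product: 24 6-methylhept-5-en-1-yne
Conditions: lithium acetylide–ethylenediamine complex, DMSO, rt
Reagents that add atoms: lithium acetylide, [Li]C#C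
Why: SN2 alkylation of lithium acetylide by the primary bromide gives the terminal alkyne.

Step 14
Reactants: 24 alkyne; 22 dienyl iodide
Product: 26 lactone as 17 with a 3-[(1E,3E,5E)-2,6,10-trimethylundeca-1,3,5,9-tetraen-1-yl] group, via alkenylalane 25 (not isolated)
Conditions: 24, Me3Al, Cp2ZrCl2 (20 mol%), CH2Cl2, rt; then 22, Pd(PPh3)4 (5 mol%), ZnCl2 (30 mol%), THF, rt
Reagents that add atoms: trimethylaluminium, C[Al](C)C
Why: Zirconium-catalysed syn-carboalumination of the terminal alkyne gives the (E)-2-methylalkenylalane, and its Negishi coupling with the alkenyl iodide proceeds with retention at both partners to the all-E triene (excess alane is consumed by the free tertiary hydroxyl, the lactone is tolerated).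

Step 15
Reactants: 26 tetraenyl lactone
Product: 27 (3R,5S,6S,10R)-10-(3-hydroxypropyl)-9-[(Z)-1-hydroxypropan-2-ylidene]-6-methyl-3-[(1E,3E,5E)-2,6,10-trimethylundeca-1,3,5,9-tetraen-1-yl]-2-oxaspiro[4.5]decan-6-ol
Conditions: i-Bu2AlH (5 equiv), CH2Cl2, −78 → 0 °C; aq. potassium sodium tartrate work-up
Reagents that add atoms: none
Why: Hydride reduction of the unsaturated lactone proceeds 1,2 at the hindered enoate and opens the temporary ring to the allylic alcohol and the 3-hydroxypropyl chain without touching the triene or the alkene geometry.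

Step 16
Reactants: 27 triol
Product: 28 (2Z)-2-[(3R,5S,6S,10R)-6-hydroxy-10-(3-hydroxypropyl)-6-methyl-3-[(1E,3E,5E)-2,6,10-trimethylundeca-1,3,5,9-tetraen-1-yl]-2-oxaspiro[4.5]decan-9-ylidene]propanal (CNP0220216.1)
Conditions: MnO2 (activated, excess), CH2Cl2, rt
Reagents that add atoms: none
Why: MnO2 oxidises only the allylic primary alcohol (chemoselective allylic oxidation), leaving the saturated primary and the tertiary alcohol, so the (Z)-enal is unveiled in the last step.

## Compound list

1 | tert-butyl(3-iodopropoxy)dimethylsilane | CC(C)(C)[Si](C)(C)OCCCI | starting material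
2 | {3-[(tert-butyldimethylsilyl)oxy]propyl}zinc iodide | CC(C)(C)[Si](C)(C)OCCC[Zn]I | intermediate
3 | {3-[(tert-butyldimethylsilyl)oxy]propyl}[(trimethylsilyl)methyl]zinc | CC(C)(C)[Si](C)(C)OCCC[Zn]C[Si](C)(C)C | intermediate
4 | 1,4-dioxaspiro[4.5]dec-6-en-8-one | O=C1C=CC2(CC1)OCCO2 | starting material
5 | [(trimethylsilyl)methyl]zinc (S)-6-{3-[(tert-butyldimethylsilyl)oxy]propyl}-1,4-dioxaspiro[4.5]dec-7-en-8-olate | C[Si](C)(C)C[Zn]OC1=C[C@H](CCCO[Si](C)(C)C(C)(C)C)C2(OCCO2)CC1 | intermediate
6 | (6S,7R)-6-{3-[(tert-butyldimethylsilyl)oxy]propyl}-7-[(dimethylamino)methyl]-1,4-dioxaspiro[4.5]decan-8-one | CN(C)C[C@H]1[C@H](CCCO[Si](C)(C)C(C)(C)C)C2(OCCO2)CCC1=O | intermediate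
7 | [(6S,7R)-6-{3-[(tert-butyldimethylsilyl)oxy]propyl}-8-oxo-1,4-dioxaspiro[4.5]decan-7-yl]-N,N,N-trimethylmethanaminium iodide | C[N+](C)(C)C[C@H]1[C@H](CCCO[Si](C)(C)C(C)(C)C)C2(OCCO2)CCC1=O.[I-] | intermediate
8 | (S)-6-{3-[(tert-butyldimethylsilyl)oxy]propyl}-7-methylidene-1,4-dioxaspiro[4.5]decan-8-one | C=C1[C@H](CCCO[Si](C)(C)C(C)(C)C)C2(OCCO2)CCC1=O | intermediate
9 | (R)-2-[(benzyloxy)methyl]oxirane | c1ccccc1COC[C@H]1CO1 | starting material
10 | lithium (S)-1-(benzyloxy)-3-iodopropan-2-olate | c1ccccc1COC[C@H](O[Li])CI | intermediate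
11 | lithium (S)-7-({[(S)-1-(benzyloxy)-3-iodopropan-2-yl]oxy}methyl)-6-{3-[(tert-butyldimethylsilyl)oxy]propyl}-1,4-dioxaspiro[4.5]dec-7-en-8-olate | c1ccccc1COC[C@@H](CI)OCC1=C(O[Li])CCC2(OCCO2)[C@H]1CCCO[Si](C)(C)C(C)(C)C | intermediate
12 | (3R,5S,10S)-3-[(benzyloxy)methyl]-10-{3-[(tert-butyldimethylsilyl)oxy]propyl}-9,9-(ethylenedioxy)-2-oxaspiro[4.5]decan-6-one | c1ccccc1COC[C@H]1C[C@@]2(CO1)[C@H](CCCO[Si](C)(C)C(C)(C)C)C3(OCCO3)CCC2=O | intermediate
13 | (3R,5S,6S,10S)-3-[(benzyloxy)methyl]-10-{3-[(tert-butyldimethylsilyl)oxy]propyl}-9,9-(ethylenedioxy)-6-methyl-2-oxaspiro[4.5]decan-6-ol | c1ccccc1COC[C@H]1C[C@@]2(CO1)[C@H](CCCO[Si](C)(C)C(C)(C)C)C3(OCCO3)CC[C@]2(C)O | intermediate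
14 | (3R,5S,6S,10S)-3-[(benzyloxy)methyl]-6-hydroxy-10-(3-hydroxypropyl)-6-methyl-2-oxaspiro[4.5]decan-9-one | c1ccccc1COC[C@H]1C[C@@]2(CO1)[C@H](CCCO)C(=O)CC[C@]2(C)O | intermediate
15 | 2-(diethoxyphosphoryl)propanoic acid (racemic) | CCOP(=O)(OCC)C(C)C(=O)O | starting material
16 | 3-[(3R,5S,6S,10S)-3-[(benzyloxy)methyl]-6-hydroxy-6-methyl-9-oxo-2-oxaspiro[4.5]decan-10-yl]propyl 2-(diethoxyphosphoryl)propanoate | c1ccccc1COC[C@H]1C[C@@]2(CO1)[C@H](CCCOC(=O)C(C)P(=O)(OCC)OCC)C(=O)CC[C@]2(C)O | intermediate
17 | (3R,5S,6S,10R)-3-[(benzyloxy)methyl]-6-hydroxy-6-methyl-2-oxaspiro[4.5]decane with a (Z)-9-(1-carboxyethylidene) group lactonised onto the oxygen of the 10-(3-oxypropyl) chain (eight-membered lactone) | c1ccccc1COC[C@H]1C[C@@]2(CO1)[C@H](CCCO3)/C(=C(/C)C3=O)CC[C@]2(C)O | intermediate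
18 | lactone as 17 with 3-(hydroxymethyl) | OC[C@H]1C[C@@]2(CO1)[C@H](CCCO3)/C(=C(/C)C3=O)CC[C@]2(C)O | intermediate
19 | lactone as 17 with 3-formyl | O=C[C@H]1C[C@@]2(CO1)[C@H](CCCO3)/C(=C(/C)C3=O)CC[C@]2(C)O | intermediate
20 | 2-(triphenylphosphoranylidene)propanal | CC(C=O)=P(c1ccccc1)(c1ccccc1)c1ccccc1 | starting material
21 | lactone as 17 with 3-[(1E)-2-methyl-3-oxoprop-1-en-1-yl] | O=C/C(C)=C/[C@H]1C[C@@]2(CO1)[C@H](CCCO3)/C(=C(/C)C3=O)CC[C@]2(C)O | intermediate
22 | lactone as 17 with 3-[(1E,3E)-4-iodo-2-methylbuta-1,3-dien-1-yl] | I/C=C/C(C)=C/[C@H]1C[C@@]2(CO1)[C@H](CCCO3)/C(=C(/C)C3=O)CC[C@]2(C)O | intermediate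
23 | 5-bromo-2-methylpent-2-ene | CC(C)=CCCBr | starting material
24 | 6-methylhept-5-en-1-yne | CC(C)=CCCC#C | intermediate
25 | [(1E)-2,6-dimethylhepta-1,5-dien-1-yl]dimethylalane | CC(C)=CCC/C(C)=C/[Al](C)C | intermediate
26 | lactone as 17 with 3-[(1E,3E,5E)-2,6,10-trimethylundeca-1,3,5,9-tetraen-1-yl] | CC(C)=CCC/C(C)=C/C=C/C(C)=C/[C@H]1C[C@@]2(CO1)[C@H](CCCO3)/C(=C(/C)C3=O)CC[C@]2(C)O | intermediate
27 | (3R,5S,6S,10R)-10-(3-hydroxypropyl)-9-[(Z)-1-hydroxypropan-2-ylidene]-6-methyl-3-[(1E,3E,5E)-2,6,10-trimethylundeca-1,3,5,9-tetraen-1-yl]-2-oxaspiro[4.5]decan-6-ol | CC(C)=CCC/C(C)=C/C=C/C(C)=C/[C@H]1C[C@@]2(CO1)[C@H](CCCO)/C(=C(/C)CO)CC[C@]2(C)O | intermediate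
28 | (2Z)-2-[(3R,5S,6S,10R)-6-hydroxy-10-(3-hydroxypropyl)-6-methyl-3-[(1E,3E,5E)-2,6,10-trimethylundeca-1,3,5,9-tetraen-1-yl]-2-oxaspiro[4.5]decan-9-ylidene]propanal | CC(C)=CCC/C(C)=C/C=C/C(C)=C/[C@H]1C[C@@]2(CO1)[C@H](CCCO)/C(=C(/C)C=O)CC[C@]2(C)O | target

## Step count and risks

Total step count: 16. Longest linear sequence: 15 steps (steps 1–12 and 14–16, from iodide 1).

Steps most likely to fail:

Step 4 (Proposed new method). The halide relay may stall at the epoxide opening, or the enolate may be consumed by Michael oligomerisation of the enone before it cyclises. The fallback uses known reactions and sets out from 9 and 8. Opening of 9 with LiI and AcOH in THF should give the iodohydrin (S)-1-(benzyloxy)-3-iodopropan-2-ol F1. Acid-catalysed oxa-Michael addition of F1 to 8 (Tf2NH, 5 mol%, CH2Cl2, 0 °C) should give the β-alkoxy ketone (6S)-7-({[(S)-1-(benzyloxy)-3-iodopropan-2-yl]oxy}methyl)-6-{3-[(tert-butyldimethylsilyl)oxy]propyl}-1,4-dioxaspiro[4.5]decan-8-one F2 as a mixture of C7 epimers. KOt-Bu in t-BuOH/THF then equilibrates the enolates; only the more substituted one can close a five-membered ring (5-exo-tet alkylation, anti to the chain), and the route is rejoined at 12.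

Step 8. Closure of the strained eight-membered ring may be outrun by intermolecular olefination, the phosphonate anion may fail to add to the hindered ketone, or the base may epimerise C10. The fallback sets out from 14. Acylation of the primary alcohol with 2-bromopropanoyl bromide (pyridine, CH2Cl2, −40 °C) should give the bromo ester 3-[(3R,5S,6S,10S)-3-[(benzyloxy)methyl]-6-hydroxy-6-methyl-9-oxo-2-oxaspiro[4.5]decan-10-yl]propyl 2-bromopropanoate F3. SmI2 (THF, high dilution, −20 °C) effects an intramolecular Reformatsky reaction templated by the samarium enolate, a method with precedent for medium-ring lactones. Acetic anhydride added to the same flask acetylates the samarium aldolate to the β-acetoxy lactone F4 (the eight-membered 9-acetoxy lactone, epimer mixture at the two new centres). DBU (toluene, rt) then eliminates acetic acid (E1cB) to the conjugated lactone, whose ring again enforces the Z geometry, and the route is rejoined at 17.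

Step 5. Facial selectivity of the methyl addition may be poor, or the hindered ketone may be enolised instead. The fallback sets out from 12. A Corey–Chaykovsky reaction with dimethylsulfoxonium methylide (Me3S(O)I, NaH, DMSO, rt → 50 °C) adds reversibly and so should place the new C–C bond equatorial, on the face of C4, giving the spiro-epoxide (3R,5S,6S,10S)-6,6-(epoxymethano) analogue of 12 F5. LiEt3BH (THF, 0 °C) opens the epoxide at its CH2 terminus to the methyl carbinol, and the route is rejoined at 13.

Further compounds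

F1 | step 4 | (S)-1-(benzyloxy)-3-iodopropan-2-ol | c1ccccc1COC[C@H](O)CI
F2 | step 4 | (6S)-7-({[(S)-1-(benzyloxy)-3-iodopropan-2-yl]oxy}methyl)-6-{3-[(tert-butyldimethylsilyl)oxy]propyl}-1,4-dioxaspiro[4.5]decan-8-one (C7 epimers) | c1ccccc1COC[C@@H](CI)OCC1C(=O)CCC2(OCCO2)[C@H]1CCCO[Si](C)(C)C(C)(C)C
F3 | step 8 | 3-[(3R,5S,6S,10S)-3-[(benzyloxy)methyl]-6-hydroxy-6-methyl-9-oxo-2-oxaspiro[4.5]decan-10-yl]propyl 2-bromopropanoate | c1ccccc1COC[C@H]1C[C@@]2(CO1)[C@H](CCCOC(=O)C(C)Br)C(=O)CC[C@]2(C)O
F4 | step 8 | eight-membered β-acetoxy lactone (9-acetoxy, saturated analogue of 17; epimers at C9 and the α-carbon) | c1ccccc1COC[C@H]1C[C@@]2(CO1)[C@@H]3CCCOC(=O)C(C)C3(OC(C)=O)CC[C@]2(C)O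
F5 | step 5 | spiro-epoxide of 12 at C6 (epoxide CH2 syn to C4, oxygen syn to C1) | c1ccccc1COC[C@H]1C[C@@]2(CO1)[C@H](CCCO[Si](C)(C)C(C)(C)C)C3(OCCO3)CC[C@@]24CO4
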